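**Retrosynthetic overview**
1. Late stage: the ring-A 3β,4α-diol is esterified at C3 with (2S,3S)-epoxyangelic acid (from a Sharpless epoxidation) and formylated at C4. Ring B is unveiled last: the C6=C7–C8=O enone and the C11 hydroxyl both come out of one temporary C8–O–Si(iPr)2–O–C11 ring (DDQ, then HF).
2. The ring-A diol comes from a 3-methoxy-2-ene-1,4-dione. C15 enters by methylenation of C4=O, and the C1 oxygen is erased by reduction/transposition (C3–OMe becomes C3=O). The 4α-OH comes from HAT hydroxylation anti to the C10 methyl, and the 3β-OH from axial hydride delivery.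
3. Key disconnection: C5–C6 and C9–C10 together, by an enantioselective Diels–Alder reaction. Flat 2-methoxy-5-methyl-1,4-benzoquinone supplies all six ring-A carbons and C14; a seven-carbon 2-silyloxydiene supplies C6–C9 and C11–C13. C5 is epimerised to the trans-decalin in the same flask.
4. Enabling feature: in ring B the C8 oxygen sits para to C5 and 1,3 to the C11 oxygen, so C6=C7–C8=C9 is a 2-oxydiene whose two oxygens can be tied into a six-membered dioxasilinane ring (s-cis lock and double protection). In ring A the vicinal C3/C4 oxygens flank C5 and the methyl sits on C10, which is the pattern of a 2-alkoxy-5-methylquinone. Its C4=O/C3–OMe pair chelates Ti, activates C5=C10 and later lets C5 epimerise.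
5. Ring order: temporary dioxasilinane ring, ring A (bought as the quinone), ring B by [4+2], dioxasilinane ring opened at the end. The oxirane ring is made separately.

Key step: step 3

Numbering: eudesmane numbering is used (C1–C10 decalin, C14 = methyl on C10, C15 = methyl on C4, C11–C13 = hydroxyisopropyl on C7). β is the face of the C10 methyl group.
Catalyst: the BINOL antipode in the Ti(IV) complex is the one that gives the adduct with the absolute configuration drawn; the sense of induction would be checked on the first adduct.

Step 1
Reactants: 1 3,4-dimethylpent-3-en-2-one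
Product: 3 4-hydroxy-4-methyl-3-methylidenepentan-2-one, via allylic hydroperoxide 2 (not isolated)
Conditions: O2, tetraphenylporphyrin (cat.), visible light, CH2Cl2, 0 °C; then PPh3, 0 °C to rt
Reagents that add atoms: dioxygen, O=O
Why: Schenck ene reaction: singlet oxygen attacks the tetrasubstituted enone with the known geminal selectivity of α,β-unsaturated carbonyl compounds, taking hydrogen from the methyl group on the acyl-bearing carbon and placing OOH on the CMe2 carbon, and PPh3 reduces the O–O bond; no stereocentre is formed.

Step 2
Reactants: 3 4-hydroxy-4-methyl-3-methylidenepentan-2-one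
Product: 4 4,4-dimethyl-5,6-dimethylidene-2,2-di(propan-2-yl)-1,3,2-dioxasilinane
Conditions: iPr2Si(OTf)2, Et3N, CH2Cl2, −78 to 0 °C
Reagents that add atoms: diisopropylsilyl bis(trifluoromethanesulfonate), CC(C)[Si](OS(=O)(=O)C(F)(F)F)(OS(=O)(=O)C(F)(F)F)C(C)C
Why: Silyl triflate/amine soft enolisation (silyl enol ether formation) on the only enolisable side of the ketone, together with O-silylation of the tertiary alcohol by the same bifunctional silicon reagent, closes a strain-free six-membered ring that forces the two C=CH2 groups s-cis; no stereocentre is formed.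

Step 3
Reactants: 4 4,4-dimethyl-5,6-dimethylidene-2,2-di(propan-2-yl)-1,3,2-dioxasilinane; 5 2-methoxy-5-methyl-1,4-benzoquinone
Product: 7 trans-fused silylene-bridged methoxy-enedione (5α-H; 10β-CH3), via cis-fused cycloadduct 6 (not isolated)
Conditions: BINOL/TiCl2(OiPr)2 (20 mol %, pre-formed over 4 Å MS; BINOL of the handedness that delivers the (10R) adduct), toluene, −60 to −10 °C; then DBU (0.3 equiv), CH2Cl2, 23 °C
Reagents that add atoms: none
Why: This is a normal-electron-demand, concerted but asynchronous [4πs+2πs] Diels–Alder reaction: the HOMO of the 2-silyloxydiene 4 (largest coefficient at the CH2 next to the C–O carbon, the future C9) meets the LUMO of quinone 5, lowered by Ti(IV) chelated between the C4 carbonyl oxygen and the C3 methoxy oxygen (largest coefficient at the methyl-bearing carbon, the future C10), so that C9–C10 runs ahead of C5–C6. The closest known reaction type is the BINOL–Ti(IV)-catalysed enantioselective Diels–Alder reaction of 2-methoxy-1,4-benzoquinones with 2-silyloxydienes, and thermal cycloadditions at the methyl-bearing double bond of this quinone are well known. Ring B is the only ring closed, as a six-membered carbocycle by intermolecular suprafacial [4+2] annulation onto the C5=C10 edge of ring A, which first gives the cis-fused adduct 6. C10 is set by the chiral titanium complex, which blocks one face of the chelated quinone, whereas C5 is first tied to C10 by the suprafacial addition and is then inverted by DBU through the C4 enolate to the more stable trans-fused 7 (5α-H), which is possible because C4 is still an sp2 carbonyl carbon and no 1,3-diaxial methyl pair yet disfavours the trans fusion. Site selectivity (C5=C10 rather than C2=C3) is secured by the methoxy group, which turns C2=C3 into an unreactive vinylogous ester double bond, and regioselectivity is secured by the match of the chelate with the C8 silyloxy group (C8 ends para to C5). Reactivity toward a quaternary centre is secured by the dioxasilinane ring, which holds the two exocyclic methylene groups s-cis and leaves both diene termini unsubstituted.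

Step 4
Reactants: 7 trans-fused silylene-bridged methoxy-enedione
Product: 8 4-methylidene vinylogous ester (C15 installed)
Conditions: Tebbe reagent (1.1 equiv), pyridine (cat.), THF/toluene, −40 to 0 °C
Reagents that add atoms: Tebbe reagent, C[Al-]1(C)C[Ti](C2C=CC=C2)(C2C=CC=C2)[Cl+]1
Why: Tebbe methylenation through titanocene methylidene ([2+2]/cycloreversion) is non-basic, so the C5 centre is kept, and it picks the C4 ketone because C1=O is a vinylogous ester carbonyl next to the quaternary C10; no new stereocentre is formed.

Step 5
Reactants: 8 4-methylidene vinylogous ester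
Product: 10 cross-conjugated 1,4(15)-dien-3-one, via 1β-allylic alcohol 9 (not isolated)
Conditions: DIBAL-H, CH2Cl2, −78 °C; then 0.5 M aq. HCl, THF, 0 °C (short contact), used directly
Reagents that add atoms: water, O
Why: Stork–Danheiser-type sequence: 1,2-reduction of the vinylogous ester carbonyl (hydride from the α face, a centre that is lost again) and mild acid hydrolysis of the resulting 3-methoxy allylic alcohol expel methanol with transposition, which erases the C1 oxygen and turns C3 into the ketone while the hindered tetrasubstituted enol silane survives.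

Step 6
Reactants: 10 cross-conjugated 1,4(15)-dien-3-one
Product: 12 4α-hydroxy-4β-methyl-1-en-3-one, via 4α-hydroperoxide 11 (not isolated)
Conditions: Mn(dpm)3 (cat.), PhSiH3, O2 (1 atm), iPrOH/CH2Cl2, 0 °C; then P(OEt)3
Reagents that add atoms: dioxygen, O=O
Why: Mukaiyama-type manganese hydride HAT (reductive α-hydroxylation of an enone): H• adds to the terminal, least hindered CH2 to give the tertiary C4 α-keto radical, O2 traps it from the α face because the axial C10 methyl screens the β face, and P(OEt)3 reduces the hydroperoxide, which sets C4 (4α-OH, 4β-CH3).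

Step 7
Reactants: 12 4α-hydroxy-4β-methyl-1-en-3-one
Product: 14 3β,4α-diol, via saturated 4α-hydroxy-3-ketone 13 (not isolated)
Conditions: H2 (1 atm), Pd/C, EtOAc, rt; filter; then NaBH4, MeOH/CH2Cl2, −40 °C
Reagents that add atoms: none
Why: Heterogeneous hydrogenation takes the unhindered disubstituted C1=C2 bond and leaves the tetrasubstituted enol silane, and borohydride then attacks the chair 3-ketone axially from the α face (the β face is blocked by the axial C4 and C10 methyl groups) to set the equatorial 3β-OH.

Step 8
Reactants: 15 methyl angelate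
Product: 16 (Z)-2-methylbut-2-en-1-ol
Conditions: DIBAL-H (2.2 equiv), CH2Cl2, −78 °C; aq. Rochelle salt
Reagents that add atoms: none
Why: DIBAL-H reduction of an α,β-unsaturated ester to the allylic alcohol proceeds by 1,2-addition at low temperature without Z/E isomerisation.

Step 9
Reactants: 16 (Z)-2-methylbut-2-en-1-ol
Product: 17 [(2R,3S)-2,3-dimethyloxiran-2-yl]methanol
Conditions: Ti(OiPr)4 (cat.), D-(−)-diisopropyl tartrate (cat.), tBuOOH, 4 Å MS, CH2Cl2, −20 °C
Reagents that add atoms: tert-butyl hydroperoxide, CC(C)(C)OO
Why: Sharpless asymmetric epoxidation: the D-(−)-tartrate/titanium complex delivers oxygen to the face that gives the 2R series (L-(+)-tartrate gives 2S-epoxy alcohols), and syn addition to the Z-alkene fixes the relative configuration, so both oxirane centres are set.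

Step 10
Reactants: 17 [(2R,3S)-2,3-dimethyloxiran-2-yl]methanol
Product: 18 (2S,3S)-2,3-dimethyloxirane-2-carboxylic acid
Conditions: RuCl3·xH2O (cat.), NaIO4, MeCN/EtOAc/H2O, 0 °C to rt
Reagents that add atoms: water, O
Why: Ruthenium tetroxide oxidation (catalytic RuCl3/NaIO4) of a 2,3-epoxy alcohol to the glycidic acid goes through the aldehyde hydrate and does not touch the oxirane centres (the C2 descriptor changes from R to S by priority only).

Step 11
Reactants: 14 3β,4α-diol; 18 (2S,3S)-2,3-dimethyloxirane-2-carboxylic acid
Product: 19 3β-epoxyangelate 4α-ol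
Conditions: DCC, DMAP (cat.), CH2Cl2, 0 °C to rt
Reagents that add atoms: none
Why: Steglich esterification acylates the equatorial secondary 3β-OH selectively because the neighbouring 4α-OH is tertiary, and it touches no stereocentre.

Step 12
Reactants: 19 3β-epoxyangelate 4α-ol
Product: 20 3β-epoxyangelate 4α-formate
Conditions: acetic formic anhydride, pyridine, DMAP (cat.), CH2Cl2, 0 °C to rt
Reagents that add atoms: acetic formic anhydride, CC(=O)OC=O
Why: Formyl transfer from the mixed anhydride (attack at the more electrophilic formyl carbon, DMAP catalysis) is the standard way to formylate a tertiary alcohol, and C4–OH is the only free hydroxyl group because C11–O is still held in the silicon ring.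

Step 13
Reactants: 20 3β-epoxyangelate 4α-formate
Product: 21 6-en-8-one 11-O-(hydroxydiisopropylsilyl) ether
Conditions: DDQ, CH2Cl2/pH 7 phosphate buffer, 0 °C to rt
Reagents that add atoms: water, O
Why: DDQ dehydrogenation of a silyl enol ether: hydride is taken from C6–H, the only allylic C–H whose loss gives an oxygen-stabilised allyl cation, and water releases the C8 ketone, so the double bond can only appear at C6=C7 (C10 is quaternary) and C5 stays untouched.

Step 14
Reactants: 21 6-en-8-one 11-O-(hydroxydiisopropylsilyl) ether
Product: 22 target CNP0171909.1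
Conditions: HF·pyridine, pyridine, THF, 0 °C
Reagents that add atoms: none
Why: Fluoride-driven cleavage of the remaining Si–O bond under buffered, weakly acidic conditions frees the tertiary C11 alcohol without harming the formate, the electron-poor glycidic ester or the enone.

**Compound list**
1 | 3,4-dimethylpent-3-en-2-one | CC(=O)C(C)=C(C)C | starting material
2 | 4-hydroperoxy-4-methyl-3-methylidenepentan-2-one | CC(=O)C(=C)C(C)(C)OO | intermediate
3 | 4-hydroxy-4-methyl-3-methylidenepentan-2-one | CC(=O)C(=C)C(C)(C)O | intermediate
4 | 4,4-dimethyl-5,6-dimethylidene-2,2-di(propan-2-yl)-1,3,2-dioxasilinane (s-cis-locked 2-silyloxydiene) | C=C1O[Si](C(C)C)(C(C)C)OC(C)(C)C1=C | intermediate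
5 | 2-methoxy-5-methyl-1,4-benzoquinone | COC1=CC(=O)C(C)=CC1=O | starting material
6 | cis-fused cycloadduct: ring A 3-methoxy-2-ene-1,4-dione, ring B C7=C8 enol silane, C8–O–Si(iPr)2–O–C11 ring, 10β-CH3, 5β-H | COC1=CC(=O)[C@]2(C)CC3=C(C[C@@H]2C1=O)C(C)(C)O[Si](C(C)C)(C(C)C)O3 | intermediate
7 | trans-fused isomer of 6 (10β-CH3, 5α-H) | COC1=CC(=O)[C@]2(C)CC3=C(C[C@H]2C1=O)C(C)(C)O[Si](C(C)C)(C(C)C)O3 | intermediate
8 | 4-methylidene derivative of 7 (3-methoxy-2,4(15)-dien-1-one) | COC1=CC(=O)[C@]2(C)CC3=C(C[C@H]2C1=C)C(C)(C)O[Si](C(C)C)(C(C)C)O3 | intermediate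
9 | 1β-alcohol of 8 | COC1=C[C@@H](O)[C@]2(C)CC3=C(C[C@H]2C1=C)C(C)(C)O[Si](C(C)C)(C(C)C)O3 | intermediate
10 | 1,4(15)-dien-3-one (5α-H, 10β-CH3), ring B still the silylene enol ether | O=C1C=C[C@]2(C)CC3=C(C[C@H]2C1=C)C(C)(C)O[Si](C(C)C)(C(C)C)O3 | intermediate
11 | 4α-hydroperoxy-4β-methyl-1-en-3-one | O=C1C=C[C@]2(C)CC3=C(C[C@H]2[C@]1(C)OO)C(C)(C)O[Si](C(C)C)(C(C)C)O3 | intermediate
12 | 4α-hydroxy-4β-methyl-1-en-3-one | O=C1C=C[C@]2(C)CC3=C(C[C@H]2[C@]1(C)O)C(C)(C)O[Si](C(C)C)(C(C)C)O3 | intermediate
13 | 4α-hydroxy-4β-methyl-3-ketone (ring A saturated) | O=C1CC[C@]2(C)CC3=C(C[C@H]2[C@]1(C)O)C(C)(C)O[Si](C(C)C)(C(C)C)O3 | intermediate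
14 | 3β,4α-diol (4β-CH3, 5α-H, 10β-CH3) | O[C@H]1CC[C@]2(C)CC3=C(C[C@H]2[C@]1(C)O)C(C)(C)O[Si](C(C)C)(C(C)C)O3 | intermediate
15 | methyl angelate, methyl (Z)-2-methylbut-2-enoate | C/C=C(/C)C(=O)OC | starting material
16 | (Z)-2-methylbut-2-en-1-ol | C/C=C(/C)CO | intermediate
17 | [(2R,3S)-2,3-dimethyloxiran-2-yl]methanol | C[C@@H]1O[C@]1(C)CO | intermediate
18 | (2S,3S)-2,3-dimethyloxirane-2-carboxylic acid (epoxyangelic acid) | C[C@@H]1O[C@]1(C)C(=O)O | intermediate
19 | 3β-[(2S,3S)-epoxyangeloyloxy]-4α-ol | C[C@@H]1O[C@]1(C)C(=O)O[C@H]1CC[C@]2(C)CC3=C(C[C@H]2[C@]1(C)O)C(C)(C)O[Si](C(C)C)(C(C)C)O3 | intermediate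
20 | 3β-[(2S,3S)-epoxyangeloyloxy]-4α-formate | C[C@@H]1O[C@]1(C)C(=O)O[C@H]1CC[C@]2(C)CC3=C(C[C@H]2[C@]1(C)OC=O)C(C)(C)O[Si](C(C)C)(C(C)C)O3 | intermediate
21 | 6-en-8-one with C11–O–Si(iPr)2OH | C[C@@H]1O[C@]1(C)C(=O)O[C@H]1CC[C@]2(C)CC(=O)C(C(C)(C)O[Si](O)(C(C)C)C(C)C)=C[C@H]2[C@]1(C)OC=O | intermediate
22 | CNP0171909.1: 3β-[(2S,3S)-epoxyangeloyloxy]-4α-formyloxy-11-hydroxyeudesm-6-en-8-one | C[C@@H]1O[C@]1(C)C(=O)O[C@H]1CC[C@]2(C)CC(=O)C(C(C)(C)O)=C[C@H]2[C@]1(C)OC=O | target

**Step count**
Total step count: 14. Longest linear sequence: 11 (steps 1–7 and 11–14).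

**Steps most likely to fail**
1. Step 3. The titanium complex may discriminate poorly between the two quinone faces. The Lewis acid may also open the diene, by desilylation or by stopping after a Mukaiyama–Michael addition. The fallback replaces asymmetric catalysis by resolution. It sets out from 4 and 5, which would be heated without catalyst in toluene (60–80 °C), where the intrinsic regiochemistry is the same. This would give 6 together with the mirror-image cis adduct F1. DBU would convert the pair into 7 and the mirror-image trans adduct F2. Preparative chromatography on a chiral stationary phase would remove the latter, and the route is rejoined at 7.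
2. Step 6. Hydrogen-atom transfer may also reach C1=C2. The exocyclic double bond of 10 may drift into the ring, with loss of the C5 centre. The capture of O2 may show poor facial selectivity.
3. Step 13. Hydride abstraction from the hindered enol silane may be slow. The cation may lose the C5 proton, which would erode the ring fusion, or over-oxidation may set in. The fallback separates unmasking from oxidation and sets out from 20. HF·pyridine would first open the silicon ring to the saturated 7α-H 11-hydroxy-8-ketone F3. IBX (DMSO/fluorobenzene, 65 °C) would then dehydrogenate it; only C6=C7 can form because C10 carries no hydrogen. The route is rejoined at 22.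

**Further compounds**
F1 | step 3 | mirror-image cis adduct (enantiomer of 6) | COC1=CC(=O)[C@@]2(C)CC3=C(C[C@H]2C1=O)C(C)(C)O[Si](C(C)C)(C(C)C)O3
F2 | step 3 | mirror-image trans adduct (enantiomer of 7) | COC1=CC(=O)[C@@]2(C)CC3=C(C[C@@H]2C1=O)C(C)(C)O[Si](C(C)C)(C(C)C)O3
F3 | step 13 | saturated 7α-H 11-hydroxy-8-ketone carrying the C3 ester and C4 formate | C[C@@H]1O[C@]1(C)C(=O)O[C@H]1CC[C@]2(C)CC(=O)[C@@H](C(C)(C)O)C[C@H]2[C@]1(C)OC=O
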